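You cannot keep free catalyst alive in these flasks: two of it go at each turn, and by this step alone 0.609 % of the charge stands at the end of the run, so reckon first what its short life is worth.

the same everywhere: starting material 0.10 M; free catalyst 0.10 mM; time 8.0 min

| run | coupling partner | second substrate | remark |
|---|---|---|---|
| Monday's | 0.200 M (fed, over 6.0 min) | 0.0500 M | all else is in the flask from the start; the feed brings no volume worth counting |
| Thursday's | 0.200 M | 0.0500 M | everything together at the start |
| Sunday's | 0.200 M | 0.0500 M (fed, over 6.0 min) | all else is in the flask from the start; the feed brings no volume worth counting |

    2 free catalyst → spent catalyst (k1 = 1700 L mol⁻¹ s⁻¹)
    coupling partner → decomposed reagent (k2 = 0.0040 s⁻¹)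
    second substrate + coupling partner + free catalyst → free catalyst + second product (k3 = 9200 L² mol⁻² s⁻¹)
    starting material + coupling partner + free catalyst → free catalyst + target (k4 = 2500 L² mol⁻² s⁻¹)

- which flask leads in amount of target, in percent of the starting material charged ("all alike" within 1.5 percentage points) (Monday's / Thursday's / Sunday's / all alike)
- how much target is there at the end, in percent of the starting material charged: Monday's
- how much target is there at the end, in percent of the starting material charged: Thursday's
- how much target is there at the end, in percent of the starting material charged: Sunday's

- where a step has two of a species, its rate is k times that concentration squared, and two are used at each turn
- run time (Monday's): 8.0 min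

The free catalyst's first half-life is 2.94 s, against 2.9 min for the coupling partner's decomposition. For a second-order fall, the run is worth the first half-life times the natural logarithm of one plus run time over first half-life: 15.0 s at full catalyst charge. Multiply that by the target step's constant, the partner charge and the catalyst charge and you have the reach, the logarithm of starting material charged over starting material left, if the partner stood at its charge: 0.750, or 52.8 % target.

But the partner doesn't stand still. Where the partner is charged at the start, as in Thursday's and Sunday's, half the reach is spent by 34.7 s, and decomposition alone has then left 87.0 % of the partner. In Sunday's, the feed has brought just 0.00483 M of second substrate by then, so take 47.9 % target. In Thursday's, second substrate stands at its charge from the start, and its step's constant is 3.68 times the target step's. Take its charge off the partner and you get 38.7 %, which is harsh but simple. In Monday's, the partner rises from zero, and a steady feed with no loss of partner gives 13.2 % by the end of the feed. That figure counts neither decomposition nor the second substrate's step, and none of the three counts the partner that the target itself uses, so expect each to run high.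

The forecast puts Sunday's first, with 10 % (8 % to 13 %) for Monday's, 35 % (31 % to 38 %) for Thursday's and 39 % (35 % to 43 %) for Sunday's, holding of the coupling partner that “feeding it starves that window”. The forecast's order is the same as the hand reckoning's, but its numbers are lower.

The simulation gives 9.96 % for Monday's, 34.9 % for Thursday's and 39.1 % for Sunday's, so Sunday's leads and the forecast stands.

In Sunday's, 78 % of the target step's turnover up to the end of the run is done by 0.800 min, whereas the partner's decomposition reaches half of its turnover up to the end of the run at 2.10 min. In Sunday's, the logarithm of starting material charged over starting material left comes to 66.1 % of the reach. Now take the neighbour of Sunday's with 4.0 × 10⁻⁵ M of free catalyst: the charge drops by a factor of 2.50, yet the reach falls just to 0.617, and the same share gives 33.5 % target. The simulation gives 32.6 % for that neighbour.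

The numbers of this flask stand for no real mixture; what happens was integrated by code.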